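Its constants stand for no real mixture; the run is a simulation.

- The question was which flask holds the most target at the end, and how much each holds.

common to all: substrate 20 mM; time 40 s
- Tuesday's: temperature 25 °C
- Sunday's: temperature −15 °C
- Thursday's: temperature 45 °C
- Saturday's: temperature 5 °C

- the flask with the highest amount of target, in percent of the substrate charged ("all alike" if they lie within 1.5 percentage points) (Tuesday's / Sunday's / Thursday's / Saturday's / all alike)
- final target, as a percentage of the substrate charged, in Tuesday's
- final target, as a percentage of the substrate charged, in Sunday's
- final target, as a percentage of the substrate charged, in Thursday's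
- final target, as a percentage of the substrate charged, in Saturday's

- constants are those at 5 °C; use the activation energies and enthalpies for any other temperature

    substrate ⇌ third isomer (K1 = 210, k1 = 0.015 s⁻¹, Ea1 = 76.0 kJ mol⁻¹, ΔH1 = −24.0 kJ mol⁻¹)
    target → over-reaction product (k2 = 9.5 × 10⁻⁴ s⁻¹, Ea2 = 83.0 kJ mol⁻¹)
    substrate ⇌ target (K3 = 12, k3 = 0.11 s⁻¹, Ea3 = 63.0 kJ mol⁻¹, ΔH3 = −56.0 kJ mol⁻¹)
    substrate ⇌ isomer of the product (K4 = 35, k4 = 0.014 s⁻¹, Ea4 = 67.0 kJ mol⁻¹, ΔH4 = −28.0 kJ mol⁻¹)
    (constants at 5 °C)

- I kept books on substrate, the limiting reagent, and began in Saturday's, where the constants apply as given.
- My carried quantity was the target share (the selectivity), the rate of making target divided by the total forward rate of substrate loss, 79.1%; c(substrate) stands in each rate, so it cancels, and time drops out with it.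
- The first entries in Saturday's were therefore 79.1% of the charge to target, 10.8% to third isomer and 10.1% to isomer of the product.
- Target could leave Saturday's flask in two ways: it fell back to substrate at 0.00917 s⁻¹ and went on to over-reaction product at 9.5 × 10⁻⁴ s⁻¹, so falling back was 9.65 times the faster.
- Each mole that fell back met the same share again, so 71.7% of the exits from target came back to target.
- That left a net drain on target of 0.00286 s⁻¹, and over 40 s the target entry fell from 79.1% to 70.6%.
- The books closed with 70.6% as target, 2.84% as over-reaction product and 26.6% as the isomers, with substrate still in transit not entered.
- Making target has a lower activation energy, 63.0 kJ mol⁻¹, than the losses to third isomer, 76.0 kJ mol⁻¹, and to isomer of the product, 67.0 kJ mol⁻¹, so the share rises as a flask is cooled; I did not carry the books to the other flasks, so I gave them no figures.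
- The forecast named Saturday's as the richest flask, with 68.5% there, 39.2% in Sunday's, 6.7% in Tuesday's and 0.83% in Thursday's; of Sunday's it said “the reaction is kinetically incomplete”.
- My 70.6% for Saturday's stood above the forecast's figure.
- The flasks gave Saturday's as the richest, with 68.5% there, 39.2% in Sunday's, 6.25% in Tuesday's and 0.834% in Thursday's.
- In Saturday's the relaxation half-life of substrate and target by their own step alone, 5.82 s, was shorter than the 46.0 s of substrate and third isomer by theirs and short against the 40 s of the run, while at 4.38 s target fell back 9.6 times faster than it went on. The share I had reckoned for the very start was 79.1%; in a flask like Saturday's left until 10 s, which held 56.8% target, target and over-reaction product together made 78.2% of the substrate consumed, and in Saturday's itself at 40 s they made less, 74.5%.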